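**Retrosynthetic overview**

1. The target is a CH2-bridged pair of a butyrylfilicinic acid ring (trione ring, C1–C6) and a 2,4-dihydroxy-6-methoxybutyrophenone ring (C1'–C6'), with no stereocentres. The strategy rests on one feature: the bridging CH2 joins C6 and C3' and is flanked by the enol oxygen on C5 and the phenol oxygen on C2' (the hydroxyl beside the aryl butyryl group). An ether between these two oxygens turns formation of the C3'–CH2 bond into closure of a six-membered 4H-pyran (xanthene) ring.
2. Disconnections, backwards: hydrolysis of the C5–O–C2' aryl vinylogous ester and of the 4'-O-sulfonate; C3'–CH2 by intramolecular Friedel–Crafts alkylation from the C6 Mannich base; C6–CH2N by Mannich reaction; C5–OAr by substitution of a vinylogous acid chloride with the phenoxide.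
3. Fragments: butyrylfilicinic acid from phloroglucinol (C-acylation, dearomatising geminal dimethylation); the arene from 5-methoxyresorcinol (C-acylation, 4'-O-tosylation).
4. Ring order: the trione ring arises by dearomatisation of the phloroglucinol ring; the temporary pyran ring closes in the key step and is opened again in the last step.
5. A tosylate, not an ether, protects the 4'-oxygen: it keeps that oxygen out of the ether formation, makes the arene too electron-poor to intercept the iminium salt, survives acid, and falls in the final hydroxide step.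

Key step: step 8

Remark: the triketones and acylphenols are tautomeric mixtures and are drawn in the enol form used for the target; 11 should exist as the ammonium/triketonate zwitterion; no configuration has to be set.

**Route**

Step 1
Reactants: 1 phloroglucinol; 2 butyryl chloride
Product: 3 1-(2,4,6-trihydroxyphenyl)butan-1-one
Conditions: AlCl3 (3.5 equiv), PhNO2, rt → 60 °C; then ice/1 M HCl
Reagents that add atoms: none
Why: Friedel–Crafts C-acylation of the very electron-rich triol should stop after one acyl group because the chelated aryl ketone–AlCl3 complex deactivates the ring.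

Step 2
Reactants: 3 1-(2,4,6-trihydroxyphenyl)butan-1-one
Product: 4 2-butanoyl-3,5-dihydroxy-4,4-dimethylcyclohexa-2,5-dien-1-one (butyrylfilicinic acid)
Conditions: NaOMe (3.5 equiv), MeI (2.5 equiv), MeOH, 0 °C → rt; then 1 M HCl; chromatography
Reagents that add atoms: iodomethane, CI
Why: Base-mediated C-methylation of the acylphloroglucinol anion (dearomatising geminal dimethylation) should place both methyl groups on one ring carbon, since the resulting acidic triketone anion is methylated further only slowly; under- and over-methylated material is separated.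

Step 3
Reactants: 5 5-methoxyresorcinol; 2 butyryl chloride
Product: 6 1-(2,4-dihydroxy-6-methoxyphenyl)butan-1-one
Conditions: AlCl3 (3 equiv), PhNO2, 0 °C → rt; then ice/1 M HCl; chromatography
Reagents that add atoms: none
Why: Friedel–Crafts acylation at C4 of 5 (ortho to one hydroxyl, para to the other, two equivalent sites) should prevail over attack between the two hydroxyls, and the symmetric 2,6-dihydroxy-4-methoxy isomer is removed by chromatography.

Step 4
Reactants: 6 1-(2,4-dihydroxy-6-methoxyphenyl)butan-1-one
Product: 7 4-butanoyl-3-hydroxy-5-methoxyphenyl 4-methylbenzenesulfonate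
Conditions: TsCl (1.05 equiv), K2CO3 (1.2 equiv), acetone, rt
Reagents that add atoms: 4-methylbenzenesulfonyl chloride, Cc1ccc(cc1)S(Cl)(=O)=O
Why: Selective O-sulfonylation of the more acidic, unchelated hydroxyl para to the ketone, the ortho hydroxyl being held in the hydrogen bond to the carbonyl; the sulfonate also lowers the nucleophilicity of the arene for step 7.

Step 5
Reactants: 4 2-butanoyl-3,5-dihydroxy-4,4-dimethylcyclohexa-2,5-dien-1-one
Product: 8 2-butanoyl-5-chloro-3-hydroxy-4,4-dimethylcyclohexa-2,5-dien-1-one
Conditions: (COCl)2 (1.05 equiv), DMF (5 mol %), CH2Cl2, 0 °C → rt; evaporated and used crude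
Reagents that add atoms: oxalyl chloride, O=C(Cl)C(Cl)=O
Why: Chlorodehydroxylation of a vinylogous acid (enol chlorooxalate, then chloride addition–elimination, as for cyclic 1,3-diones), in which the free C5 hydroxyl should react before the enol locked in the hydrogen bond to the butyryl carbonyl.

Step 6
Reactants: 8 2-butanoyl-5-chloro-3-hydroxy-4,4-dimethylcyclohexa-2,5-dien-1-one; 7 4-butanoyl-3-hydroxy-5-methoxyphenyl 4-methylbenzenesulfonate
Product: 9 2-butanoyl-5-[2-butanoyl-3-methoxy-5-(tosyloxy)phenoxy]-3-hydroxy-4,4-dimethylcyclohexa-2,5-dien-1-one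
Conditions: Cs2CO3 (2.5 equiv), DMF, 4 Å MS, rt → 60 °C; then 1 M HCl
Reagents that add atoms: none
Why: Nucleophilic vinylic substitution (addition–elimination) of the vinylogous acid chloride by the phenoxide, whose only free oxygen is the one beside the butyryl group, so the ether is formed through C2'–O.

Step 7
Reactants: 9 2-butanoyl-5-[2-butanoyl-3-methoxy-5-(tosyloxy)phenoxy]-3-hydroxy-4,4-dimethylcyclohexa-2,5-dien-1-one; 10 Eschenmoser's salt (N,N-dimethylmethyleneiminium iodide)
Product: 11 2-butanoyl-5-[2-butanoyl-3-methoxy-5-(tosyloxy)phenoxy]-6-[(dimethylamino)methyl]-3-hydroxy-4,4-dimethylcyclohexa-2,5-dien-1-one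
Conditions: iPr2NEt (1.1 equiv), MeCN, rt → 50 °C; aqueous work-up at pH 7
Reagents that add atoms: none
Why: Mannich aminomethylation with a preformed iminium salt at C6, the α-carbon of the vinylogous ester and the only C–H carbon of the trione ring, while the acylated and sulfonylated arene should be too electron-poor to compete.

Step 8
Reactants: 11 2-butanoyl-5-[2-butanoyl-3-methoxy-5-(tosyloxy)phenoxy]-6-[(dimethylamino)methyl]-3-hydroxy-4,4-dimethylcyclohexa-2,5-dien-1-one
Product: 13 2,5-dibutanoyl-3-hydroxy-6-methoxy-4,4-dimethyl-1-oxo-4,9-dihydro-1H-xanthen-8-yl 4-methylbenzenesulfonate, via methylene oxocarbenium ion 12 (not isolated)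
Conditions: CF3CO2H (5 equiv), (CF3)2CHOH, 0.01 M, 50 °C
Reagents that add atoms: none
Why: The protonated amino group leaves as dimethylamine with electron push from the aryloxy oxygen, giving the 2-methylene oxocarbenium (1-aryloxyallyl) cation 12, whose methylene terminus is attacked by the tethered arene carbon C3' (ortho to the ether oxygen, para to the methoxy group); proton loss restores the arene. The closest known reaction type is the intramolecular Friedel–Crafts alkylation of arenes by electrophiles released from Mannich bases, as in the acid closure of 2-aryloxybenzyl cations to xanthenes. The 4H-pyran ring closes in a 6-endo-trig mode, the methylene carbon and C6 both lying in the new ring. No stereocentre is formed. The step needs site selectivity on the arene, and the tether secures it: the other carbon ortho to the ether oxygen carries the butyryl group, and the carbon between the sulfonate and the methoxy group cannot reach the methylene carbon. Both trione carbons that could act as nucleophiles (C2 and C6) are substituted, so no trione–trione dimer can form, and dilution should suppress intermolecular arene alkylation.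

Step 9
Reactants: 13 2,5-dibutanoyl-3-hydroxy-6-methoxy-4,4-dimethyl-1-oxo-4,9-dihydro-1H-xanthen-8-yl 4-methylbenzenesulfonate
Product: 14 2-butanoyl-6-[(3-butanoyl-2,6-dihydroxy-4-methoxyphenyl)methyl]-3,5-dihydroxy-4,4-dimethylcyclohexa-2,5-dien-1-one (target)
Conditions: NaOH (2 M aq, 10 equiv), 1,4-dioxane, N2, rt → 40 °C; then 1 M HCl, 0 °C
Reagents that add atoms: sodium hydroxide, [Na+].[OH-]
Why: Saponification of the aryl vinylogous ester (hydroxide adds at C5 and the phenoxide leaves, opening the pyran) and hydroxide attack at sulfur of the aryl sulfonate activated by the para ketone both end in stabilised anions and are therefore irreversible; the treatment is kept cool, oxygen-free and short because methylene-bridged acylphloroglucinols scramble by retro-Friedel–Crafts cleavage in warm alkali.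

**Compound list**

1 | phloroglucinol (benzene-1,3,5-triol) | Oc1cc(O)cc(O)c1 | starting material
2 | butyryl chloride (butanoyl chloride) | CCCC(Cl)=O | starting material
3 | 1-(2,4,6-trihydroxyphenyl)butan-1-one | CCCC(=O)c1c(O)cc(O)cc1O | intermediate
4 | 2-butanoyl-3,5-dihydroxy-4,4-dimethylcyclohexa-2,5-dien-1-one (butyrylfilicinic acid) | CCCC(=O)C1=C(O)C(C)(C)C(O)=CC1=O | intermediate
5 | 5-methoxyresorcinol (5-methoxybenzene-1,3-diol) | COc1cc(O)cc(O)c1 | starting material
6 | 1-(2,4-dihydroxy-6-methoxyphenyl)butan-1-one | CCCC(=O)c1c(O)cc(O)cc1OC | intermediate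
7 | 4-butanoyl-3-hydroxy-5-methoxyphenyl 4-methylbenzenesulfonate | CCCC(=O)c1c(O)cc(OS(=O)(=O)c2ccc(C)cc2)cc1OC | intermediate
8 | 2-butanoyl-5-chloro-3-hydroxy-4,4-dimethylcyclohexa-2,5-dien-1-one | CCCC(=O)C1=C(O)C(C)(C)C(Cl)=CC1=O | intermediate
9 | 2-butanoyl-5-[2-butanoyl-3-methoxy-5-(tosyloxy)phenoxy]-3-hydroxy-4,4-dimethylcyclohexa-2,5-dien-1-one | CCCC(=O)C1=C(O)C(C)(C)C(Oc2cc(OS(=O)(=O)c3ccc(C)cc3)cc(OC)c2C(=O)CCC)=CC1=O | intermediate
10 | Eschenmoser's salt (N,N-dimethylmethyleneiminium iodide) | C[N+](C)=C.[I-] | starting material
11 | 2-butanoyl-5-[2-butanoyl-3-methoxy-5-(tosyloxy)phenoxy]-6-[(dimethylamino)methyl]-3-hydroxy-4,4-dimethylcyclohexa-2,5-dien-1-one | CCCC(=O)C1=C(O)C(C)(C)C(Oc2cc(OS(=O)(=O)c3ccc(C)cc3)cc(OC)c2C(=O)CCC)=C(CN(C)C)C1=O | intermediate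
12 | methylene oxocarbenium ion from 11 (6-methylidene trione ring with C5=O+–aryl) | CCCC(=O)C1=C(O)C(C)(C)C(=[O+]c2cc(OS(=O)(=O)c3ccc(C)cc3)cc(OC)c2C(=O)CCC)C(=C)C1=O | intermediate
13 | 2,5-dibutanoyl-3-hydroxy-6-methoxy-4,4-dimethyl-1-oxo-4,9-dihydro-1H-xanthen-8-yl 4-methylbenzenesulfonate | CCCC(=O)C1=C(O)C(C)(C)C2=C(Cc3c(OS(=O)(=O)c4ccc(C)cc4)cc(OC)c(C(=O)CCC)c3O2)C1=O | intermediate
14 | 2-butanoyl-6-[(3-butanoyl-2,6-dihydroxy-4-methoxyphenyl)methyl]-3,5-dihydroxy-4,4-dimethylcyclohexa-2,5-dien-1-one | CCCC(=O)C1=C(O)C(C)(C)C(O)=C(Cc2c(O)cc(OC)c(C(=O)CCC)c2O)C1=O | target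

**Step count**

Total: 9 steps. Longest linear sequence: 7 steps (1, 2, 5, 6, 7, 8, 9, from phloroglucinol).

**Steps most likely to fail**

Step 8. Ionisation of the C–N bond may be slow, because the cation carries a carbonyl group on its central carbon. Retro-Mannich loss of the iminium ion and intermolecular alkylation could then outrun ring closure. The fallback gives up the tether and sets out from 4 and 6, returning at 14. Compound 4 is aminomethylated with 10 in CH2Cl2 at rt (C6 of the enolised dione is its only nucleophilic carbon) to the Mannich base 2-butanoyl-6-[(dimethylamino)methyl]-3,5-dihydroxy-4,4-dimethylcyclohexa-2,5-dien-1-one F1. Heated with 6 in 1,4-dioxane at 80 °C, this should lose dimethylamine to the methylene trione 2-butanoyl-3-hydroxy-4,4-dimethyl-6-methylidenecyclohex-2-ene-1,5-dione F2 (not isolated). The carbon of 6 between its two hydroxyls should add to F2 in a conjugate manner and give 14 directly. Without the tether, the isomer bridged at the carbon between hydroxyl and methoxy and the symmetric dimers would have to be removed by chromatography.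

Step 6. Under base the chloride 8 is deprotonated to its triketonate, so addition of the hindered, chelated phenoxide at C5 may be slow. Hydrolysis of the chloride, sulfonyl transfer between phenoxides and material chlorinated at the wrong enol in step 5 could then take over. The fallback masks the triketone; it sets out from 4 and returns at 9. BF3·OEt2 in CH2Cl2 should convert the chelated enol of 4 into the O,O-difluoroboron chelate of 4 F3. With (COCl)2 and catalytic DMF only the free C5 hydroxyl can then react, giving the difluoroboron chelate of 8 F4, a neutral and strongly activated vinylogous acid chloride. This should take up 7 with iPr2NEt in CH2Cl2 at rt to give the difluoroboron chelate of 9 F5. Warming with NaOAc in THF/H2O removes boron and delivers 9.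

Step 7. C6 is the α-carbon of a push–pull alkene and may react sluggishly with the iminium ion. Reversible attack at the triketonate oxygens or C2 could hold the reagent, and forcing conditions could bring aminomethylation of the arene or of a ketone α-carbon. The fallback sets out from 9 and returns at 13, leaving out 11. Paraformaldehyde and CF3CO2H in (CF3)2CHOH at high dilution supply protonated formaldehyde, a much stronger electrophile. It should hydroxymethylate C6 to the 6-(hydroxymethyl) analogue of 11 F6 (not isolated), which ionises in the same acid to cation 12 and closes to 13, as in the classical acid condensation of diaryl ethers with formaldehyde to xanthenes.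

**Further compounds**

F1 | step 8 | 2-butanoyl-6-[(dimethylamino)methyl]-3,5-dihydroxy-4,4-dimethylcyclohexa-2,5-dien-1-one | CCCC(=O)C1=C(O)C(C)(C)C(O)=C(CN(C)C)C1=O
F2 | step 8 | 2-butanoyl-3-hydroxy-4,4-dimethyl-6-methylidenecyclohex-2-ene-1,5-dione | CCCC(=O)C1=C(O)C(C)(C)C(=O)C(=C)C1=O
F3 | step 6 | O,O-difluoroboron chelate of 4 (boron bridging the butyryl oxygen and the C3 enol oxygen) | CCCC1=[O+][B-](F)(F)OC2=C1C(=O)C=C(O)C2(C)C
F4 | step 6 | O,O-difluoroboron chelate of 8 | CCCC1=[O+][B-](F)(F)OC2=C1C(=O)C=C(Cl)C2(C)C
F5 | step 6 | O,O-difluoroboron chelate of 9 | CCCC1=[O+][B-](F)(F)OC2=C1C(=O)C=C(Oc1cc(OS(=O)(=O)c3ccc(C)cc3)cc(OC)c1C(=O)CCC)C2(C)C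
F6 | step 7 | 2-butanoyl-5-[2-butanoyl-3-methoxy-5-(tosyloxy)phenoxy]-3-hydroxy-6-(hydroxymethyl)-4,4-dimethylcyclohexa-2,5-dien-1-one | CCCC(=O)C1=C(O)C(C)(C)C(Oc2cc(OS(=O)(=O)c3ccc(C)cc3)cc(OC)c2C(=O)CCC)=C(CO)C1=O
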